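**Plan**

1. Atom labels are those of ent-kaurane. Retrosynthesis: the lactol, the C15 ketone and the two acetates come from a lactone, a silyl-protected C15 alcohol and a ring A 1,2-dione. Bonds C3–C4 and C5–C10 are then cut together, which opens ring A and the seven-membered ring B at once and leaves an ester C6(=O)–O–C7. The C10=C1 enone is cut back to a C10 alkyne, C8–C15 to an enolate alkylation and C8–C7 to a carbonylation of (R)-carvone.
2. Enabling feature: ring A (C1–C5, C10) carries oxygen on C1 and C2, so it is the cyclohexene of a 2-silyloxy diene C10=C1–C2=C3 attached to C9. The C6–O–C7 bridge of the lactol ring B (C5–C6–O–C7–C8–C9–C10) is a built-in ester tether that holds a 3-methylbut-2-enoate (C4=C5, both C4 methyls, C6) on C8 beside that diene.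
3. Forward order: ring C is carvone; ring D is closed by reductive enolate alkylation; C10 and C15 are oxidised, C16=C17 hydrogenated, the side chain extended to the (E)-enone and C9=C11 epoxidised. Rings A and B then form together in the key step. Ring A oxidation and reduction, lactone-to-lactol reduction, acetylation and C15 oxidation finish the route.
4. Stereochemistry: C13 from (R)-carvone; C8 forced by the bridge; C16 by exo-face hydrogenation; C9 and C11 by exo-face epoxidation; C10 and C5 in the key step (tether on C8, C9 stereocentre, (E)-diene, exo transition state); C1 and C2 by β-face hydride delivery; C6 is an equilibrating lactol centre.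

Key step: step 14

Remark: α denotes the face of the C20 methyl group and β the opposite face. The lactol carbon C6 epimerises through the hydroxy aldehyde; the epimer of the target is assumed to be the one favoured at equilibrium, and C6 is drawn with that configuration from compound 25 on.

**Route**

Step 1
Reactants: 1 (R)-(–)-carvone
Product: 3 (3R)-6-methyl-3-(prop-1-en-2-yl)cyclohexa-1,5-dien-1-yl trifluoromethanesulfonate, via lithium dienolate 2 (not isolated)
Conditions: LiN(SiMe3)2, THF, –78 °C; PhNTf2, –78 to 0 °C
Reagents that add atoms: N-phenylbis(trifluoromethanesulfonimide), O=S(=O)(N(c1ccccc1)S(=O)(=O)C(F)(F)F)C(F)(F)F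
Why: Kinetic deprotonation at the α′-methylene should give the cross-conjugated dienolate 2, which is O-sulfonylated to the dienyl triflate (enol triflate formation) without touching the stereocentre inherited from carvone (future C13).

Step 2
Reactants: 3 dienyl triflate
Product: 4 methyl (3R)-6-methyl-3-(prop-1-en-2-yl)cyclohexa-1,5-diene-1-carboxylate
Conditions: Pd(OAc)2 (cat), PPh3, CO (1 atm), MeOH, Et3N, DMF, 60 °C
Reagents that add atoms: carbon monoxide, [C-]#[O+]; methanol, CO
Why: Palladium-catalysed methoxycarbonylation of the dienyl triflate (oxidative addition, CO insertion, methanolysis) should attach C7 to C8 as a methyl ester.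

Step 3
Reactants: 4 dienoate
Product: 5 methyl (3R)-3-(3-chloroprop-1-en-2-yl)-6-methylcyclohexa-1,5-diene-1-carboxylate
Conditions: Ca(OCl)2, solid CO2, CH2Cl2/H2O, 0 °C
Reagents that add atoms: calcium hypochlorite, [Ca+2].[O-]Cl.[O-]Cl
Why: Ene-type allylic chlorination by hypochlorous acid generated in situ should occur at the electron-rich isopropenyl group rather than at the ester-deactivated ring diene, as it does with carvone itself, and gives the 2-(chloromethyl)vinyl group (C15, C16, C17).

Step 4
Reactants: 5 chloro dienoate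
Product: 7 methyl (1R,5R)-2-methyl-6-methylidenebicyclo[3.2.1]oct-2-ene-1-carboxylate, via lithium ester dienolate 6 (not isolated)
Conditions: LiBH(s-Bu)3, THF, –78 °C to rt
Reagents that add atoms: none
Why: Conjugate hydride addition to C14 of the dienoate should give dienolate 6, whose α-carbon C8 displaces the allylic chloride in a 5-exo-tet closure of ring D (reductive enolate alkylation; attack at either allyl terminus gives the same product), and because the two-carbon bridge can only span C8 and C13 on one face the new quaternary centre C8 is fixed by C13.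

Step 5
Reactants: 7 bicyclic ester
Product: 8 methyl 7-exo-hydroxy-2-(hydroxymethyl)-6-methylidenebicyclo[3.2.1]oct-2-ene-1-carboxylate (bridgeheads as in 7; 7-OH syn to the one-carbon bridge)
Conditions: SeO2 (0.5 equiv), t-BuOOH (5 equiv), CH2Cl2, rt
Reagents that add atoms: tert-butyl hydroperoxide, CC(C)(C)OO
Why: Selenium dioxide allylic oxidation (ene reaction then [2,3]-sigmatropic shift) should hydroxylate the only hydrogen-bearing allylic carbon at the more substituted end of each alkene, the C9 methyl (C10) and the ring D methylene C15, the latter from the open exo face, although the C15 configuration is of no consequence.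

Step 6
Reactants: 8 diol
Product: 9 methyl 7-exo-hydroxy-2-(hydroxymethyl)-6-endo-methylbicyclo[3.2.1]oct-2-ene-1-carboxylate
Conditions: H2 (1 atm), RhCl(PPh3)3 (cat), benzene, rt
Reagents that add atoms: none
Why: RhCl(PPh3)3 should hydrogenate the unhindered 1,1-disubstituted C16=C17 alkene much faster than the trisubstituted C9=C11 alkene, and delivery of hydrogen to the exo face of ring D turns C17 into the endo methyl group, which is the C16 configuration of the target.

Step 7
Reactants: 9 dihydro diol
Product: 10 methyl 2-formyl-7-exo-hydroxy-6-endo-methylbicyclo[3.2.1]oct-2-ene-1-carboxylate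
Conditions: MnO2, CH2Cl2, rt
Reagents that add atoms: none
Why: MnO2 oxidises only the allylic primary alcohol (C10) to the enal, the now saturated secondary C15 alcohol being inert.

Step 8
Reactants: 10 hydroxy enal
Product: 11 methyl 7-exo-(tert-butyldimethylsilyloxy)-2-formyl-6-endo-methylbicyclo[3.2.1]oct-2-ene-1-carboxylate
Conditions: t-BuMe2SiOTf, 2,6-lutidine, CH2Cl2, –78 to 0 °C
Reagents that add atoms: tert-butyldimethylsilyl trifluoromethanesulfonate, CC(C)(C)[Si](C)(C)OS(=O)(=O)C(F)(F)F
Why: Silylation with the silyl triflate protects the hindered secondary C15 hydroxyl, which must stay distinct from the ring A hydroxyls until its late oxidation.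

Step 9
Reactants: 11 silyloxy enal
Product: 12 methyl 7-exo-(tert-butyldimethylsilyloxy)-2-ethynyl-6-endo-methylbicyclo[3.2.1]oct-2-ene-1-carboxylate
Conditions: Me3SiCHN2, LiN(i-Pr)2, THF, –78 °C; then 11, –78 to 0 °C
Reagents that add atoms: trimethylsilyldiazomethane, C[Si](C)(C)C=[N+]=[N-]
Why: Colvin homologation (addition of lithiated trimethylsilyldiazomethane to the aldehyde, Peterson-type elimination and 1,2-shift in the alkylidene carbene) should give the terminal enyne, the hindered bridgehead ester being left alone at low temperature.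

Step 10
Reactants: 12 enyne ester
Product: 13 [7-exo-(tert-butyldimethylsilyloxy)-2-ethynyl-6-endo-methylbicyclo[3.2.1]oct-2-en-1-yl]methanol
Conditions: i-Bu2AlH (3 equiv), CH2Cl2, –78 to 0 °C; aq potassium sodium tartrate
Reagents that add atoms: none
Why: i-Bu2AlH reduces the bridgehead ester to the primary alcohol C7–OH, the oxygen that will become the ring oxygen of ring B.

Step 11
Reactants: 13 enyne alcohol, 14 3-methylbut-2-enoyl chloride
Product: 15 [7-exo-(tert-butyldimethylsilyloxy)-2-ethynyl-6-endo-methylbicyclo[3.2.1]oct-2-en-1-yl]methyl 3-methylbut-2-enoate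
Conditions: pyridine, DMAP (cat), CH2Cl2, 0 °C
Reagents that add atoms: none
Why: DMAP-catalysed acylation of the primary neopentyl alcohol with the acid chloride in pyridine (no stronger base, so that deconjugation through the vinylketene is avoided) attaches the dienophile C4=C5 with C6 and both C4 methyl groups.

Step 12
Reactants: 15 enyne ester
Product: 17 [7-exo-(tert-butyldimethylsilyloxy)-6-endo-methyl-2-[(E)-4-oxopent-2-en-2-yl]bicyclo[3.2.1]oct-2-en-1-yl]methyl 3-methylbut-2-enoate, via (E)-alkenyl(dimethyl)alane 16 (not isolated)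
Conditions: AlMe3, (C5H5)2ZrCl2 (cat), CH2Cl2, 0 °C to rt; then CH3COCl, Pd(PPh3)4 (cat), THF, 0 °C
Reagents that add atoms: trimethylaluminium, C[Al](C)C; acetyl chloride, CC(Cl)=O
Why: Zirconium-catalysed syn carboalumination (Negishi carboalumination) should place the methyl group C20 on the internal alkyne carbon C10 and aluminium on the terminal carbon C1, and palladium-catalysed acylation of the alkenylalane with retention then gives the (E)-enone with C9 trans to the acetyl group C2–C3.

Step 13
Reactants: 17 dienone ester
Product: 18 2,3-exo-epoxide of 17 (kaurane 9α,11α-epoxide; oxygen anti to the two-carbon bridge)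
Conditions: mCPBA, NaHCO3, CH2Cl2, 0 °C
Reagents that add atoms: 3-chloroperoxybenzoic acid, OOC(=O)c1cccc(Cl)c1
Why: Prilezhaev epoxidation should take place at the most electron-rich alkene, the γ,δ-alkene C9=C11 of the dienone, from the exo face of the bicyclo[3.2.1]octene (anti to the two-carbon bridge and its endo methyl group), which sets C9 and C11 as in the target.

Step 14
Reactants: 18 epoxy enone ester
Product: 20 tetracyclic lactone with ring A as C1=C2 triethylsilyl enol ether (C5 and C10 as in the target; seven-membered lactone C5–C6(=O)–O–C7; 9α,11α-epoxide; 15-exo-OSi-t-BuMe2; 16-methyl), via triethylsilyl dienol ether 19 (not isolated)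
Conditions: Et3SiOTf, Et3N, CH2Cl2, –78 °C; then toluene (0.01 M), BHT, 180 °C, sealed tube
Reagents that add atoms: triethylsilyl trifluoromethanesulfonate, CC[Si](CC)(CC)OS(=O)(=O)C(F)(F)F
Why: Soft enolisation of the methyl ketone gives the 2-silyloxy diene C3=C2(OSiEt3)–C1=C10 (19), which on heating adds to the tethered 3-methylbut-2-enoate C4=C5 in a concerted but asynchronous thermal [4+2] cycloaddition in which the nucleophilic terminus C3 bonds ahead to the β-carbon C4 and the α-carbon C5 then closes onto C10. The closest known reaction types are the ester-tethered type 1 intramolecular Diels–Alder reaction of dienyl acrylates and the cycloadditions of 4,4-disubstituted 2-silyloxy dienes with β,β-disubstituted acceptors. Ring A (six-membered carbocycle C1–C5/C10) is closed by both new bonds as the cycloadduct ring, and the seven-membered lactone ring B (C5–C6–O–C7–C8–C9–C10) is closed through the C5–C10 bond in the fused mode because the tether starts at the diene terminus C10. C5 is set by suprafacial addition to the (E)-diene (C9 outside, C20 inside) through the transition state with the lactone carbonyl C6 exo, away from the C2 silyloxy group, which places C6 trans to C9 and H5 anti to C20 (trans ring fusion). C10 is set by the adjacent epoxide stereocentre C9 and the tether on C8: the C20 methyl takes the position between C11 and the epoxide oxygen, away from the quaternary C8, and the enoate held by C7 then reaches C10 only from the diene face that looks toward C7 and the epoxide oxygen. The step needs regioselectivity (secured by the tether and by the matched polarity of C3 and C4), exo and π-facial selectivity (secured as just described) and a rate that outruns [1,5]-hydrogen shift in the cis-methyl diene and opening of the vinyl epoxide, for which the intramolecularity, the two ring atoms C8 and C9 within the five-atom tether and the electron-rich diene are relied on.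

Step 15
Reactants: 20 cycloadduct
Product: 22 1β-hydroxy-2-ketone (lactone, epoxide and 15-silyl ether unchanged), via silyloxy epoxide 21 (not isolated)
Conditions: dimethyldioxirane (1.2 equiv), acetone/CH2Cl2, –78 to –20 °C; then citric acid, MeOH, 0 °C
Reagents that add atoms: dimethyldioxirane, CC1(C)OO1
Why: Rubottom oxidation (epoxidation of the silyl enol ether, expected from the less hindered β face, then acid-induced opening and desilylation of 21) should give the C1-hydroxy C2-ketone regiospecifically, and the C1 configuration is erased in step 16.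

Step 16
Reactants: 22 α-ketol
Product: 23 1,2-dione (lactone, epoxide and 15-silyl ether unchanged)
Conditions: Dess–Martin periodinane, NaHCO3, CH2Cl2, rt
Reagents that add atoms: none
Why: Dess–Martin oxidation of the α-ketol should give the 1,2-dione, which can enolise only toward C3 because C10 is quaternary.

Step 17
Reactants: 23 dione
Product: 24 1α,2α-diol (lactone, epoxide and 15-silyl ether unchanged)
Conditions: NaBH4, MeOH/CH2Cl2, –40 to 0 °C
Reagents that add atoms: none
Why: NaBH4 should deliver hydride to C1 axially from the β face (the α face being screened by the C20 methyl group) and then to C2 from the β face (the α face being screened by the syn-axial C20 and C4 methyl groups), so that both hydroxyls end up α (1-equatorial, 2-axial) while the lactone, epoxide and silyl ether are untouched.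

Step 18
Reactants: 24 diol lactone
Product: 25 1α,2α-diol lactol (C6 hemiacetal; 15-silyl ether)
Conditions: i-Bu2AlH (4 equiv), CH2Cl2, –78 °C; aq potassium sodium tartrate
Reagents that add atoms: none
Why: At low temperature i-Bu2AlH reduction of the seven-membered lactone should stop at the aluminium hemiacetal, which gives the lactol on work-up.

Step 19
Reactants: 25 triol
Product: 26 1α,2α,6-triacetate (15-silyl ether)
Conditions: Ac2O, DMAP, Et3N, CH2Cl2, 40 °C
Reagents that add atoms: acetic anhydride, CC(=O)OC(C)=O
Why: DMAP-catalysed acetylation esterifies the two secondary hydroxyls of ring A and at the same time masks the lactol hydroxyl as an anomeric acetate for the oxidation in step 21.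

Step 20
Reactants: 26 triacetate silyl ether
Product: 27 1α,2α,6-triacetate 15-alcohol
Conditions: Bu4NF, AcOH, THF, rt
Reagents that add atoms: none
Why: Acetic acid-buffered fluoride should remove the silyl ether from O15 without acetate migration or epoxide opening.

Step 21
Reactants: 27 C15 alcohol
Product: 28 1α,2α,6-triacetate 15-ketone
Conditions: Dess–Martin periodinane, NaHCO3, CH2Cl2, rt
Reagents that add atoms: none
Why: Dess–Martin oxidation under buffered, non-enolising conditions should convert the C15 alcohol into the ketone without epimerising the adjacent C16 centre.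

Step 22
Reactants: 28 keto triacetate
Product: 29 CNP0210140.1 (target)
Conditions: PhCH2NH2, THF, rt
Reagents that add atoms: none
Why: Aminolysis is selective for the anomeric (acetal) acetate, which is far more electrophilic than the two hindered secondary acetates, and the liberated lactol equilibrates to the C6 configuration of the target.

**Compound list**

1 | (R)-(–)-carvone, (5R)-2-methyl-5-(prop-1-en-2-yl)cyclohex-2-en-1-one | O=C1C[C@@H](CC=C1C)C(C)=C | starting material
2 | lithium (3R)-6-methyl-3-(prop-1-en-2-yl)cyclohexa-1,5-dien-1-olate | [Li+].[O-]C1=C[C@@H](CC=C1C)C(C)=C | intermediate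
3 | (3R)-6-methyl-3-(prop-1-en-2-yl)cyclohexa-1,5-dien-1-yl trifluoromethanesulfonate | FC(F)(F)S(=O)(=O)OC1=C[C@@H](CC=C1C)C(C)=C | intermediate
4 | methyl (3R)-6-methyl-3-(prop-1-en-2-yl)cyclohexa-1,5-diene-1-carboxylate | COC(=O)C1=C[C@@H](CC=C1C)C(C)=C | intermediate
5 | methyl (3R)-3-(3-chloroprop-1-en-2-yl)-6-methylcyclohexa-1,5-diene-1-carboxylate | COC(=O)C1=C[C@@H](CC=C1C)C(=C)CCl | intermediate
6 | lithium dienolate of methyl (5R)-5-(3-chloroprop-1-en-2-yl)-2-methylcyclohex-2-ene-1-carboxylate | [Li+].COC([O-])=C1C[C@@H](CC=C1C)C(=C)CCl | intermediate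
7 | methyl (1R,5R)-2-methyl-6-methylidenebicyclo[3.2.1]oct-2-ene-1-carboxylate | COC(=O)[C@@]12C[C@@H](CC=C1C)C(=C)C2 | intermediate
8 | methyl 7-exo-hydroxy-2-(hydroxymethyl)-6-methylidenebicyclo[3.2.1]oct-2-ene-1-carboxylate | COC(=O)[C@@]12C[C@@H](CC=C1CO)C(=C)[C@@H]2O | intermediate
9 | methyl 7-exo-hydroxy-2-(hydroxymethyl)-6-endo-methylbicyclo[3.2.1]oct-2-ene-1-carboxylate | COC(=O)[C@@]12C[C@@H](CC=C1CO)[C@@H](C)[C@@H]2O | intermediate
10 | methyl 2-formyl-7-exo-hydroxy-6-endo-methylbicyclo[3.2.1]oct-2-ene-1-carboxylate | COC(=O)[C@@]12C[C@@H](CC=C1C=O)[C@@H](C)[C@@H]2O | intermediate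
11 | methyl 7-exo-(tert-butyldimethylsilyloxy)-2-formyl-6-endo-methylbicyclo[3.2.1]oct-2-ene-1-carboxylate | COC(=O)[C@@]12C[C@@H](CC=C1C=O)[C@@H](C)[C@@H]2O[Si](C)(C)C(C)(C)C | intermediate
12 | methyl 7-exo-(tert-butyldimethylsilyloxy)-2-ethynyl-6-endo-methylbicyclo[3.2.1]oct-2-ene-1-carboxylate | COC(=O)[C@@]12C[C@@H](CC=C1C#C)[C@@H](C)[C@@H]2O[Si](C)(C)C(C)(C)C | intermediate
13 | [7-exo-(tert-butyldimethylsilyloxy)-2-ethynyl-6-endo-methylbicyclo[3.2.1]oct-2-en-1-yl]methanol | OC[C@@]12C[C@@H](CC=C1C#C)[C@@H](C)[C@@H]2O[Si](C)(C)C(C)(C)C | intermediate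
14 | 3-methylbut-2-enoyl chloride | CC(C)=CC(Cl)=O | starting material
15 | 3-methylbut-2-enoate of 13 | CC(C)=CC(=O)OC[C@@]12C[C@@H](CC=C1C#C)[C@@H](C)[C@@H]2O[Si](C)(C)C(C)(C)C | intermediate
16 | (E)-alkenyl(dimethyl)alane from 15 (C20 methyl on C10, aluminium on C1) | CC(C)=CC(=O)OC[C@@]12C[C@@H](CC=C1/C(C)=C/[Al](C)C)[C@@H](C)[C@@H]2O[Si](C)(C)C(C)(C)C | intermediate
17 | (E)-enone: 2-[(E)-4-oxopent-2-en-2-yl] analogue of 15 | CC(C)=CC(=O)OC[C@@]12C[C@@H](CC=C1/C(C)=C/C(C)=O)[C@@H](C)[C@@H]2O[Si](C)(C)C(C)(C)C | intermediate
18 | 9α,11α-epoxide of 17 (2,3-exo-epoxide of the bicycle) | CC(C)=CC(=O)OC[C@@]12C[C@@H](C[C@H]3O[C@]31/C(C)=C/C(C)=O)[C@@H](C)[C@@H]2O[Si](C)(C)C(C)(C)C | intermediate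
19 | triethylsilyl dienol ether of 18 (2-silyloxy diene C3=C2–C1=C10) | CC(C)=CC(=O)OC[C@@]12C[C@@H](C[C@H]3O[C@]31/C(C)=C/C(=C)O[Si](CC)(CC)CC)[C@@H](C)[C@@H]2O[Si](C)(C)C(C)(C)C | intermediate
20 | tetracyclic lactone, C1=C2 triethylsilyl enol ether, 9α,11α-epoxide, 15-exo-silyl ether | CC[Si](CC)(CC)OC1CC(C)(C)[C@H]2C(=O)OC[C@@]34C[C@@H](C[C@H]5O[C@]53[C@]2(C)C=1)[C@@H](C)[C@@H]4O[Si](C)(C)C(C)(C)C | intermediate
21 | 1β,2β-epoxy-2α-triethylsilyloxy derivative of 20 | CC[Si](CC)(CC)O[C@@]16CC(C)(C)[C@H]2C(=O)OC[C@@]34C[C@@H](C[C@H]5O[C@]53[C@]2(C)[C@@H]1O6)[C@@H](C)[C@@H]4O[Si](C)(C)C(C)(C)C | intermediate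
22 | 1β-hydroxy-2-ketone | O=C1CC(C)(C)[C@H]2C(=O)OC[C@@]34C[C@@H](C[C@H]5O[C@]53[C@]2(C)[C@@H]1O)[C@@H](C)[C@@H]4O[Si](C)(C)C(C)(C)C | intermediate
23 | 1,2-dione | O=C1CC(C)(C)[C@H]2C(=O)OC[C@@]34C[C@@H](C[C@H]5O[C@]53[C@]2(C)C1=O)[C@@H](C)[C@@H]4O[Si](C)(C)C(C)(C)C | intermediate
24 | 1α,2α-diol lactone | O[C@H]1CC(C)(C)[C@H]2C(=O)OC[C@@]34C[C@@H](C[C@H]5O[C@]53[C@]2(C)[C@H]1O)[C@@H](C)[C@@H]4O[Si](C)(C)C(C)(C)C | intermediate
25 | 1α,2α-diol lactol | O[C@H]1CC(C)(C)[C@H]2[C@H](O)OC[C@@]34C[C@@H](C[C@H]5O[C@]53[C@]2(C)[C@H]1O)[C@@H](C)[C@@H]4O[Si](C)(C)C(C)(C)C | intermediate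
26 | 1α,2α,6-triacetate 15-silyl ether | CC(=O)O[C@H]1CC(C)(C)[C@H]2[C@H](OC(C)=O)OC[C@@]34C[C@@H](C[C@H]5O[C@]53[C@]2(C)[C@H]1OC(C)=O)[C@@H](C)[C@@H]4O[Si](C)(C)C(C)(C)C | intermediate
27 | 1α,2α,6-triacetate 15-alcohol | CC(=O)O[C@H]1CC(C)(C)[C@H]2[C@H](OC(C)=O)OC[C@@]34C[C@@H](C[C@H]5O[C@]53[C@]2(C)[C@H]1OC(C)=O)[C@@H](C)[C@@H]4O | intermediate
28 | 1α,2α,6-triacetate 15-ketone | CC(=O)O[C@H]1CC(C)(C)[C@H]2[C@H](OC(C)=O)OC[C@@]34C[C@@H](C[C@H]5O[C@]53[C@]2(C)[C@H]1OC(C)=O)[C@@H](C)C4=O | intermediate
29 | CNP0210140.1 | CC(=O)O[C@H]1CC(C)(C)[C@H]2[C@H](O)OC[C@@]34C[C@@H](C[C@H]5O[C@]53[C@]2(C)[C@H]1OC(C)=O)[C@@H](C)C4=O | target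

**Step count and risks**

Total step count: 22. Longest linear sequence: 22 steps (1 to 29); 14 is used as purchased.

Steps most likely to fail:

Step 14. The cycloaddition may be too slow, because the trisubstituted enoate must react through the cisoid ester conformer and a seven-membered tether ring. In that case [1,5]-hydrogen shift of the cis-methyl diene, thermal opening of the vinyl epoxide, or poor exo and π-facial discrimination can take over. The fallback sets out from 17, which has no epoxide, and builds the two bonds by an ionic, stepwise route at low temperature. Excess Et3SiOTf and Et3N in CH2Cl2 (–78 °C to rt), the conditions of the intramolecular double Michael reaction, convert 17 into the triethylsilyl dienol ether F1. C3 of F1 adds to C4 of the silyl-activated enoate (Mukaiyama–Michael addition), and the ketene acetal carbon C5 so formed adds to C10 of the activated enone to give the 9(11)-ene tetracycle F2. F2 is then treated with dimethyldioxirane (2.5 equiv), which oxidises both the silyl enol ether and the C9=C11 alkene (α face, anti to the two-carbon bridge) to give 21. After the citric acid and methanol treatment of step 15 the route is rejoined at 22.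

Step 4. Hydride may displace the allylic chloride or attack the ester carbonyl before conjugate addition, and the dienolate may alkylate at C11 (γ) instead of C8. The fallback sets out from 4 and replaces the chloride by a leaving group that is inert to hydride and is ionised only by palladium. SeO2 with t-BuOOH oxidises the isopropenyl methyl group selectively (the ring diene is deactivated by the ester) to the allylic alcohol F3, and Ac2O in pyridine gives the allylic acetate F4. LiBH(s-Bu)3 at –78 °C then gives the enolate F5 as its tri-sec-butylborane complex, and addition of Pd(PPh3)4 (catalytic) closes ring D by intramolecular Tsuji–Trost allylation at C8, which returns to 7.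

Step 5. Over-oxidation (C10 to the aldehyde, C15 to the enone) and unequal rates at the two alkenes may give mixtures of oxidation levels. The fallback sets out from 7 and separates the two oxidations. SeO2 (catalytic) with one equivalent of t-BuOOH at 0 °C oxidises the more electron-rich trisubstituted alkene position first to give the C10 alcohol F6, and MnO2 converts it into the enal F7, which deactivates C9=C11. A second SeO2/t-BuOOH oxidation then acts only at C15 to give F8, and hydrogenation over RhCl(PPh3)3 as in step 6 returns to the route at 10.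

**Further compounds**

F1 | step 14 | triethylsilyl dienol ether of 17 (9(11)-ene analogue of 19) | CC(C)=CC(=O)OC[C@@]12C[C@@H](CC=C1/C(C)=C/C(=C)O[Si](CC)(CC)CC)[C@@H](C)[C@@H]2O[Si](C)(C)C(C)(C)C
F2 | step 14 | 9(11)-ene analogue of 20 (tetracyclic lactone, C1=C2 triethylsilyl enol ether) | CC[Si](CC)(CC)OC1CC(C)(C)[C@H]2C(=O)OC[C@@]34C[C@@H](CC=C3[C@]2(C)C=1)[C@@H](C)[C@@H]4O[Si](C)(C)C(C)(C)C
F3 | step 4 | methyl (3R)-3-(3-hydroxyprop-1-en-2-yl)-6-methylcyclohexa-1,5-diene-1-carboxylate | COC(=O)C1=C[C@@H](CC=C1C)C(=C)CO
F4 | step 4 | methyl (3R)-3-(3-acetoxyprop-1-en-2-yl)-6-methylcyclohexa-1,5-diene-1-carboxylate | COC(=O)C1=C[C@@H](CC=C1C)C(=C)COC(C)=O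
F5 | step 4 | lithium dienolate of methyl (5R)-5-(3-acetoxyprop-1-en-2-yl)-2-methylcyclohex-2-ene-1-carboxylate | [Li+].COC([O-])=C1C[C@@H](CC=C1C)C(=C)COC(C)=O
F6 | step 5 | methyl (1R,5R)-2-(hydroxymethyl)-6-methylidenebicyclo[3.2.1]oct-2-ene-1-carboxylate | COC(=O)[C@@]12C[C@@H](CC=C1CO)C(=C)C2
F7 | step 5 | methyl (1R,5R)-2-formyl-6-methylidenebicyclo[3.2.1]oct-2-ene-1-carboxylate | COC(=O)[C@@]12C[C@@H](CC=C1C=O)C(=C)C2
F8 | step 5 | methyl 2-formyl-7-exo-hydroxy-6-methylidenebicyclo[3.2.1]oct-2-ene-1-carboxylate | COC(=O)[C@@]12C[C@@H](CC=C1C=O)C(=C)[C@@H]2O
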